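The pyranone ring (ring C) is closed late, at the C3–C4 bond, by an enantioselective intramolecular Stetter-type addition. The feature exploited is the 2'-hydroxyl of ring B, ortho to C1': once fluoride unmasks it, the phenoxide expels a benzylic acetate, so that C3 becomes the exocyclic carbon of an ortho-quinone methide, while a chiral triazolylidene turns the ring A aldehyde carbon (C4) into an acyl anion equivalent. One operation therefore forms ring C and sets C3. The precursor is an open aryl 2-aryl-2-acetoxyethyl ether, assembled by Williamson coupling of a ring B phenacyl bromide with a protected phloroglucinaldehyde, Stille prenylation and ketone reduction.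

Key step: step 9

Remark: positions are numbered as in isoflavanones (ring C: O1, C2, C3, C4; ring A: C4a–C8a; ring B: C1'–C6') and the target is the (3R) enantiomer. The catalyst of step 9 is (5aS,10bR)-2-(pentafluorophenyl)-5a,10b-dihydro-4H,6H-indeno[2,1-b][1,2,4]triazolo[4,3-d][1,4]oxazin-2-ium tetrafluoroborate; its sense of induction is assigned by analogy only, and the antipodal salt is used if a pilot run shows the opposite sense.

Step 1
Reactants: 1 1-(2,3-dihydroxy-4-methoxyphenyl)ethan-1-one
Product: 2 1-(5-bromo-2,3-dihydroxy-4-methoxyphenyl)ethan-1-one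
Conditions: Br2 (1.05 equiv), NaOAc, AcOH, 15 °C
Reagents that add atoms: bromine, BrBr
Why: Electrophilic aromatic bromination is directed to C5, which is para to the 2-hydroxyl, ortho to the methoxy group and meta to the deactivating acetyl group, while NaOAc takes up HBr so that the methyl ketone does not enolise and brominate.

Step 2
Reactants: 2 1-(5-bromo-2,3-dihydroxy-4-methoxyphenyl)ethan-1-one
Product: 3 1-[5-bromo-2-hydroxy-4-methoxy-3-(methoxymethoxy)phenyl]ethan-1-one
Conditions: MOMCl (1.1 equiv), i-Pr2NEt, CH2Cl2, 0 °C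
Reagents that add atoms: chloromethyl methyl ether, COCCl
Why: Williamson-type O-alkylation with one equivalent of MOMCl takes the free 3-hydroxyl, because the 2-hydroxyl is tied up in a hydrogen bond to the acetyl oxygen and is far less nucleophilic.

Step 3
Reactants: 3 1-[5-bromo-2-hydroxy-4-methoxy-3-(methoxymethoxy)phenyl]ethan-1-one
Product: 5 2-bromo-1-[5-bromo-2-(tert-butyldimethylsilyloxy)-4-methoxy-3-(methoxymethoxy)phenyl]ethan-1-one, via silyl enol ether 4 (not isolated)
Conditions: TBSOTf (2.4 equiv), Et3N, CH2Cl2, 0 °C; then NBS, THF, −78 → 0 °C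
Reagents that add atoms: tert-butyldimethylsilyl trifluoromethanesulfonate, CC(C)(C)[Si](C)(C)OS(=O)(=O)C(F)(F)F; N-bromosuccinimide, O=C1CCC(=O)N1Br
Why: TBSOTf/Et3N silylates the chelated phenol and, by soft enolisation that never passes through a free enolate, the methyl ketone, and NBS then brominates the silyl enol ether 4 at carbon to give the phenacyl bromide while the aryl silyl ether stays in place.

Step 4
Reactants: 6 2,4,6-trihydroxybenzaldehyde
Product: 7 2-hydroxy-4,6-bis(methoxymethoxy)benzaldehyde
Conditions: MOMCl (2.1 equiv), i-Pr2NEt, CH2Cl2, 0 °C → rt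
Reagents that add atoms: chloromethyl methyl ether, COCCl
Why: O-Alkylation with two equivalents of MOMCl stops at the bis-ether because the last ortho hydroxyl is locked in a hydrogen bond to the formyl oxygen, and this free phenol is the one needed for the ether link.

Step 5
Reactants: 5 2-bromo-1-[5-bromo-2-(tert-butyldimethylsilyloxy)-4-methoxy-3-(methoxymethoxy)phenyl]ethan-1-one; 7 2-hydroxy-4,6-bis(methoxymethoxy)benzaldehyde
Product: 8 2-{2-[5-bromo-2-(tert-butyldimethylsilyloxy)-4-methoxy-3-(methoxymethoxy)phenyl]-2-oxoethoxy}-4,6-bis(methoxymethoxy)benzaldehyde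
Conditions: K2CO3, acetone, 0 °C → rt
Reagents that add atoms: none
Why: Williamson ether synthesis, in which the chelated but acidic phenol of 7 is deprotonated by K2CO3 and displaces bromide from the highly SN2-reactive phenacyl bromide at room temperature, mild enough to leave the aryl silyl ether intact and to avoid intramolecular aldol (Rap–Stoermer) closure onto the aldehyde.

Step 6
Reactants: 8 2-{2-[5-bromo-2-(tert-butyldimethylsilyloxy)-4-methoxy-3-(methoxymethoxy)phenyl]-2-oxoethoxy}-4,6-bis(methoxymethoxy)benzaldehyde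
Product: 9 2-{2-[2-(tert-butyldimethylsilyloxy)-4-methoxy-3-(methoxymethoxy)-5-(3-methylbut-2-en-1-yl)phenyl]-2-oxoethoxy}-4,6-bis(methoxymethoxy)benzaldehyde
Conditions: tributyl(3-methylbut-2-en-1-yl)stannane, Pd(PPh3)4 (5 mol %), DMF, 90 °C
Reagents that add atoms: tributyl(3-methylbut-2-en-1-yl)stannane, CC(C)=CC[Sn](CCCC)(CCCC)CCCC
Why: The Migita–Kosugi–Stille coupling runs under neutral conditions that tolerate the aldehyde, the ketone and the acetal and silyl ethers, and reductive elimination at the unsubstituted terminus of the prenyl ligand should give the linear 3-methylbut-2-enyl arene.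

Step 7
Reactants: 9 2-{2-[2-(tert-butyldimethylsilyloxy)-4-methoxy-3-(methoxymethoxy)-5-(3-methylbut-2-en-1-yl)phenyl]-2-oxoethoxy}-4,6-bis(methoxymethoxy)benzaldehyde
Product: 12 2-{2-[2-(tert-butyldimethylsilyloxy)-4-methoxy-3-(methoxymethoxy)-5-(3-methylbut-2-en-1-yl)phenyl]-2-hydroxyethoxy}-4,6-bis(methoxymethoxy)benzaldehyde (racemic), via keto N-tert-butyl aldimine 10 (not isolated), via hydroxy N-tert-butyl aldimine 11 (not isolated)
Conditions: t-BuNH2, MgSO4, CH2Cl2, rt; NaBH4, MeOH, −20 °C; 10% aq. citric acid, THF, rt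
Reagents that add atoms: water, O
Why: The aldehyde condenses with tert-butylamine to the aldimine 10 while the aryl ketone does not, NaBH4 in cold methanol then reduces only the ketone (masking of an aldehyde as its Schiff base during ketone reduction) and mild aqueous acid hydrolyses 11 back to the aldehyde; the new carbinol centre is formed racemic, which is of no consequence because this carbon becomes trigonal in step 9.

Step 8
Reactants: 12 2-{2-[2-(tert-butyldimethylsilyloxy)-4-methoxy-3-(methoxymethoxy)-5-(3-methylbut-2-en-1-yl)phenyl]-2-hydroxyethoxy}-4,6-bis(methoxymethoxy)benzaldehyde (racemic)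
Product: 13 1-[2-(tert-butyldimethylsilyloxy)-4-methoxy-3-(methoxymethoxy)-5-(3-methylbut-2-en-1-yl)phenyl]-2-[2-formyl-3,5-bis(methoxymethoxy)phenoxy]ethyl acetate (racemic)
Conditions: Ac2O, pyridine, DMAP (cat.), CH2Cl2, 0 °C
Reagents that add atoms: acetic anhydride, CC(=O)OC(C)=O
Why: DMAP-catalysed acetylation converts the benzylic hydroxyl into the acetate nucleofuge required for quinone methide formation, and the configuration of this centre is irrelevant.

Step 9
Reactants: 13 1-[2-(tert-butyldimethylsilyloxy)-4-methoxy-3-(methoxymethoxy)-5-(3-methylbut-2-en-1-yl)phenyl]-2-[2-formyl-3,5-bis(methoxymethoxy)phenoxy]ethyl acetate (racemic)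
Product: 15 (3R)-3-[2-hydroxy-4-methoxy-3-(methoxymethoxy)-5-(3-methylbut-2-en-1-yl)phenyl]-5,7-bis(methoxymethoxy)-2,3-dihydro-4H-chromen-4-one, via ortho-quinone methide 14 (not isolated)
Conditions: (5aS,10bR)-triazolium tetrafluoroborate of the remark (20 mol %), i-Pr2NEt (20 mol %), CsF (1.5 equiv), 18-crown-6 (1.5 equiv), THF (0.02 M), −20 → 0 °C; then AcOH
Reagents that add atoms: none
Why: Proposed new method: fluoride cleaves the aryl silyl ether of 13 and the 2'-phenoxide expels the benzylic acetate to give the ortho-quinone methide 14, in which C3 is the electrophilic exocyclic terminus of an enone built into ring B, while the triazolylidene adds to the ring A aldehyde and the resulting acyl anion equivalent (C4) attacks C3, ring B regaining aromaticity and the catalyst being released from the new ketone. The closest known reaction types are the enantioselective intramolecular Stetter reaction of salicylaldehyde-derived ethers, which closes chroman-4-ones at the same bond with this triazolium family, the carbene-catalysed ring closure of such aldehydes onto a tether carbon bearing a leaving group, and carbene catalysis on ortho-quinone methides released by fluoride from silyl-protected precursors. Ring C closes in a 6-exo-trig mode, the C3=C1' double bond of 14 lying outside the new ring. The C3 stereocentre is set in the C–C bond-forming step by the aminoindanol scaffold of the catalyst, which blocks one face of the acyl anion equivalent so that it meets a single enantiotopic face of the (E)-configured exocyclic carbon; the racemic carbinol centre of 13 is erased in 14. The step needs ring closure to outrun 1,5-hydrogen shift and oligomerisation of 14 and needs the product not to enolise: acetate re-adds reversibly to 14 and keeps its stationary concentration low, high dilution disfavours intermolecular capture, the MOM group on O3' keeps the quinone methide neutral and electrophilic, and the only base left is acetate, removed by the cold acidic quench.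

Step 10
Reactants: 15 (3R)-3-[2-hydroxy-4-methoxy-3-(methoxymethoxy)-5-(3-methylbut-2-en-1-yl)phenyl]-5,7-bis(methoxymethoxy)-2,3-dihydro-4H-chromen-4-one
Product: 16 (3R)-3-[2,3-dihydroxy-4-methoxy-5-(3-methylbut-2-en-1-yl)phenyl]-5,7-dihydroxy-2,3-dihydro-4H-chromen-4-one
Conditions: ZnBr2, n-PrSH, CH2Cl2, 0 °C
Reagents that add atoms: none
Why: ZnBr2-assisted thiolysis of the three aryl methoxymethyl acetals should be complete within minutes at 0 °C under non-basic conditions, so the enolisable C3–H next to the C4 ketone should keep its configuration, and the prenyl group, which has no ortho hydroxyl, cannot cyclise.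

Compound list
1 | 1-(2,3-dihydroxy-4-methoxyphenyl)ethan-1-one | CC(=O)c1ccc(OC)c(O)c1O | starting material
2 | 1-(5-bromo-2,3-dihydroxy-4-methoxyphenyl)ethan-1-one | CC(=O)c1cc(Br)c(OC)c(O)c1O | intermediate
3 | 1-[5-bromo-2-hydroxy-4-methoxy-3-(methoxymethoxy)phenyl]ethan-1-one | CC(=O)c1cc(Br)c(OC)c(OCOC)c1O | intermediate
4 | tert-butyl({1-[5-bromo-2-(tert-butyldimethylsilyloxy)-4-methoxy-3-(methoxymethoxy)phenyl]ethenyl}oxy)dimethylsilane | C=C(O[Si](C)(C)C(C)(C)C)c1cc(Br)c(OC)c(OCOC)c1O[Si](C)(C)C(C)(C)C | intermediate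
5 | 2-bromo-1-[5-bromo-2-(tert-butyldimethylsilyloxy)-4-methoxy-3-(methoxymethoxy)phenyl]ethan-1-one | BrCC(=O)c1cc(Br)c(OC)c(OCOC)c1O[Si](C)(C)C(C)(C)C | intermediate
6 | 2,4,6-trihydroxybenzaldehyde | O=Cc1c(O)cc(O)cc1O | starting material
7 | 2-hydroxy-4,6-bis(methoxymethoxy)benzaldehyde | COCOc1cc(O)c(C=O)c(OCOC)c1 | intermediate
8 | 2-{2-[5-bromo-2-(tert-butyldimethylsilyloxy)-4-methoxy-3-(methoxymethoxy)phenyl]-2-oxoethoxy}-4,6-bis(methoxymethoxy)benzaldehyde | COc1c(Br)cc(C(=O)COc2cc(OCOC)cc(OCOC)c2C=O)c(O[Si](C)(C)C(C)(C)C)c1OCOC | intermediate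
9 | 2-{2-[2-(tert-butyldimethylsilyloxy)-4-methoxy-3-(methoxymethoxy)-5-(3-methylbut-2-en-1-yl)phenyl]-2-oxoethoxy}-4,6-bis(methoxymethoxy)benzaldehyde | COc1c(CC=C(C)C)cc(C(=O)COc2cc(OCOC)cc(OCOC)c2C=O)c(O[Si](C)(C)C(C)(C)C)c1OCOC | intermediate
10 | (E)-N-tert-butyl aldimine of 9 (ketone intact) | COc1c(CC=C(C)C)cc(C(=O)COc2cc(OCOC)cc(OCOC)c2/C=N/C(C)(C)C)c(O[Si](C)(C)C(C)(C)C)c1OCOC | intermediate
11 | (E)-N-tert-butyl aldimine of 12 (racemic secondary alcohol) | COc1c(CC=C(C)C)cc(C(O)COc2cc(OCOC)cc(OCOC)c2/C=N/C(C)(C)C)c(O[Si](C)(C)C(C)(C)C)c1OCOC | intermediate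
12 | 2-{2-[2-(tert-butyldimethylsilyloxy)-4-methoxy-3-(methoxymethoxy)-5-(3-methylbut-2-en-1-yl)phenyl]-2-hydroxyethoxy}-4,6-bis(methoxymethoxy)benzaldehyde (racemic) | COc1c(CC=C(C)C)cc(C(O)COc2cc(OCOC)cc(OCOC)c2C=O)c(O[Si](C)(C)C(C)(C)C)c1OCOC | intermediate
13 | 1-[2-(tert-butyldimethylsilyloxy)-4-methoxy-3-(methoxymethoxy)-5-(3-methylbut-2-en-1-yl)phenyl]-2-[2-formyl-3,5-bis(methoxymethoxy)phenoxy]ethyl acetate (racemic) | COc1c(CC=C(C)C)cc(C(OC(C)=O)COc2cc(OCOC)cc(OCOC)c2C=O)c(O[Si](C)(C)C(C)(C)C)c1OCOC | intermediate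
14 | 2-{(2E)-2-[4-methoxy-5-(methoxymethoxy)-3-(3-methylbut-2-en-1-yl)-6-oxocyclohexa-2,4-dien-1-ylidene]ethoxy}-4,6-bis(methoxymethoxy)benzaldehyde | O=C1C(OCOC)=C(OC)C(CC=C(C)C)=C/C1=C\COc1cc(OCOC)cc(OCOC)c1C=O | intermediate
15 | (3R)-3-[2-hydroxy-4-methoxy-3-(methoxymethoxy)-5-(3-methylbut-2-en-1-yl)phenyl]-5,7-bis(methoxymethoxy)-2,3-dihydro-4H-chromen-4-one | COc1c(CC=C(C)C)cc([C@@H]2COc3cc(OCOC)cc(OCOC)c3C2=O)c(O)c1OCOC | intermediate
16 | (3R)-3-[2,3-dihydroxy-4-methoxy-5-(3-methylbut-2-en-1-yl)phenyl]-5,7-dihydroxy-2,3-dihydro-4H-chromen-4-one | COc1c(CC=C(C)C)cc([C@@H]2COc3cc(O)cc(O)c3C2=O)c(O)c1O | target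

Total step count: 10. Longest linear sequence: 9 steps (steps 1, 2, 3, 5, 6, 7, 8, 9, 10); step 4 prepares the ring A partner.

Steps most likely to fail

Step 9 (proposed new method). The quinone methide may be lost to 1,5-hydrogen shift or oligomerisation before ring closure, the electron-rich, doubly ortho-substituted aldehyde may be too slow to form the acyl anion equivalent, or C3 may lose its configuration by enolisation in the fluoride medium. The fallback closes the same bond with known chemistry and sets out from keto aldehyde 9. A triazolium-catalysed intramolecular crossed benzoin reaction (aldehyde carbon onto the ketone; achiral triazolium salt, Et3N, THF) should give the racemic ketol 3-aryl-3-hydroxy-5,7-bis(methoxymethoxy)chroman-4-one F1. Dehydration with the Burgess reagent (toluene, 60 °C) should give the isoflavone F2. Asymmetric transfer hydrogenation with RuCl[(R,R)-TsDPEN](p-cymene) or its antipode in HCO2H/Et3N reduces the enone double bond and then the ketone under dynamic kinetic resolution, and should give the cis-(3R,4R)-isoflavan-4-ol F3. Oxidation with Dess–Martin periodinane buffered with NaHCO3 should give the (3R)-configured silyl-protected isoflavanone F4 without touching C3. TBAF buffered with AcOH (THF, 0 °C) then removes the silyl group and the route is rejoined at 15.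

Step 7. The hindered aldimine may be reduced along with the ketone, or the amine may promote intramolecular Mannich or aldol closure of the keto aldehyde to a benzofuran. The fallback sets out from 9: both carbonyl groups are reduced with NaBH4 (MeOH, 0 °C) to the racemic diol F5, and the primary benzylic alcohol alone is reoxidised with TEMPO/PhI(OAc)2 (CH2Cl2, rt), which should return the route to 12.

Step 6. The prenyl group may be transferred with allylic transposition, which would place a 1,1-dimethylallyl group on the ring. The fallback sets out from 8: Stille coupling with allyltributylstannane, which has no such ambiguity, should give the allyl arene F6, and cross-metathesis with 2-methylbut-2-ene using the second-generation Grubbs catalyst RuCl2(=CHPh)(H2IMes)(PCy3) (CH2Cl2, 40 °C) should give 9.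

Further compounds
F1 | step 9 | 3-[2-(tert-butyldimethylsilyloxy)-4-methoxy-3-(methoxymethoxy)-5-(3-methylbut-2-en-1-yl)phenyl]-3-hydroxy-5,7-bis(methoxymethoxy)-2,3-dihydro-4H-chromen-4-one (racemic) | COc1c(CC=C(C)C)cc(C2(O)COc3cc(OCOC)cc(OCOC)c3C2=O)c(O[Si](C)(C)C(C)(C)C)c1OCOC
F2 | step 9 | 3-[2-(tert-butyldimethylsilyloxy)-4-methoxy-3-(methoxymethoxy)-5-(3-methylbut-2-en-1-yl)phenyl]-5,7-bis(methoxymethoxy)-4H-chromen-4-one | COc1c(CC=C(C)C)cc(-c2coc3cc(OCOC)cc(OCOC)c3c2=O)c(O[Si](C)(C)C(C)(C)C)c1OCOC
F3 | step 9 | (3R,4R)-3-[2-(tert-butyldimethylsilyloxy)-4-methoxy-3-(methoxymethoxy)-5-(3-methylbut-2-en-1-yl)phenyl]-5,7-bis(methoxymethoxy)-3,4-dihydro-2H-chromen-4-ol (cis) | COc1c(CC=C(C)C)cc([C@@H]2COc3cc(OCOC)cc(OCOC)c3[C@@H]2O)c(O[Si](C)(C)C(C)(C)C)c1OCOC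
F4 | step 9 | (3R)-3-[2-(tert-butyldimethylsilyloxy)-4-methoxy-3-(methoxymethoxy)-5-(3-methylbut-2-en-1-yl)phenyl]-5,7-bis(methoxymethoxy)-2,3-dihydro-4H-chromen-4-one | COc1c(CC=C(C)C)cc([C@@H]2COc3cc(OCOC)cc(OCOC)c3C2=O)c(O[Si](C)(C)C(C)(C)C)c1OCOC
F5 | step 7 | 1-[2-(tert-butyldimethylsilyloxy)-4-methoxy-3-(methoxymethoxy)-5-(3-methylbut-2-en-1-yl)phenyl]-2-[2-(hydroxymethyl)-3,5-bis(methoxymethoxy)phenoxy]ethan-1-ol (racemic) | COc1c(CC=C(C)C)cc(C(O)COc2cc(OCOC)cc(OCOC)c2CO)c(O[Si](C)(C)C(C)(C)C)c1OCOC
F6 | step 6 | 2-{2-[2-(tert-butyldimethylsilyloxy)-4-methoxy-3-(methoxymethoxy)-5-(prop-2-en-1-yl)phenyl]-2-oxoethoxy}-4,6-bis(methoxymethoxy)benzaldehyde | COc1c(CC=C)cc(C(=O)COc2cc(OCOC)cc(OCOC)c2C=O)c(O[Si](C)(C)C(C)(C)C)c1OCOC
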